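**Retrosynthetic overview**

1. The last ring made is pyran ring F of the lower unit, cut at O1–C2 and C4a–C4 into a ring-D phenol (already carrying the upper flavan unit) and (2R,3S)-3-(4-benzyloxyphenyl)oxirane-2-carbaldehyde; one [3+3] annulation joins them and delivers C2, C3 and C4 of ring F.
2. Enabling feature: in ring D the phenol oxygen O1 is flanked by C4a, its only free ortho carbon (C4a is para to O7, and the para position C6 already carries C4 of ring C). The chain C2–C3–C4 bears oxygen on C3 and C4 and the electron-rich ring E on C2, which is the imprint of a trans-epoxy aldehyde (carbonyl carbon = C4, benzylic epoxide carbon = C2).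
3. Interflavanyl bond C4(ring C)–C6(ring D): Friedel–Crafts alkylation of a ketal-protected pyrogallol phenol by a flavan-3,4-diol, done before ring F exists, so the ionisable 4-OH of the lower unit never meets acid or a second electrophile.
4. Upper unit: ring C from a chalcone by Juliá–Colonna epoxidation, acid ring closure to the trans-dihydroflavonol and hydride reduction. The epoxy aldehyde comes from 4-(benzyloxy)benzaldehyde by olefination, reduction, Sharpless epoxidation and oxidation.
5. Ring order: ring C (step 5), then ring F (step 13); rings A, B, D and E are bought as arenes; global hydrogenolysis ends the route.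

Key step: step 13

Remark: oritin = (2R,3S)-2,3-trans-4′,7,8-trihydroxyflavan-3-ol, ent-oritin its enantiomer; rings A/B/C belong to the upper (4-aryl) unit and D/E/F to the lower unit (D benzo, E 4-hydroxyphenyl, F pyran); O1, C2, C3, C4, C4a are flavan locants.
Assumption: poly-D-leucine is taken as a purchasable catalyst (otherwise it is made by polymerising D-leucine N-carboxyanhydride).

**Route**

Step 1
Reactants: 1 gallacetophenone [1-(2,3,4-trihydroxyphenyl)ethan-1-one]
Product: 2 1-[3,4-bis(benzyloxy)-2-hydroxyphenyl]ethan-1-one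
Conditions: BnBr (2.1 equiv), K2CO3, DMF, rt
Reagents that add atoms: benzyl bromide BrCc1ccccc1
Why: Williamson etherification under mild base should benzylate the 3- and 4-hydroxyls, while the 2-hydroxyl, hydrogen-bonded to the acetyl carbonyl, stays free.

Step 2
Reactants: 2 1-[3,4-bis(benzyloxy)-2-hydroxyphenyl]ethan-1-one
Product: 3 1-[3,4-bis(benzyloxy)-2-(methoxymethoxy)phenyl]ethan-1-one
Conditions: NaH, MOMCl, DMF, 0 °C → rt
Reagents that add atoms: chloromethyl methyl ether COCCl
Why: O-alkylation of the sodium phenoxide by the reactive α-chloro ether (Williamson type) masks the chelated phenol, which would otherwise divert the peroxide epoxidation of step 4 into oxidative cyclisation.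

Step 3
Reactants: 3 1-[3,4-bis(benzyloxy)-2-(methoxymethoxy)phenyl]ethan-1-one; 4 4-(benzyloxy)benzaldehyde
Product: 5 (E)-1-[3,4-bis(benzyloxy)-2-(methoxymethoxy)phenyl]-3-[4-(benzyloxy)phenyl]prop-2-en-1-one
Conditions: KOH, EtOH, rt
Reagents that add atoms: none
Why: Claisen–Schmidt condensation of the methyl ketone with a non-enolisable aldehyde should give the conjugated (E)-chalcone as the thermodynamic alkene.

Step 4
Reactants: 5 (E)-chalcone
Product: 6 [3,4-bis(benzyloxy)-2-(methoxymethoxy)phenyl][(2S,3R)-3-[4-(benzyloxy)phenyl]oxiran-2-yl]methanone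
Conditions: poly-D-leucine, urea–H2O2, DBU, THF, rt
Reagents that add atoms: hydrogen peroxide (as its urea adduct) OO
Why: In the Juliá–Colonna epoxidation the helical polypeptide binds the chalcone and delivers hydroperoxide to one enone face, so poly-D-leucine should give the trans-(2S,3R)-epoxy ketone (the mirror image of the poly-L-leucine product), fixing the carbons that become C3 and C2 of ring C.

Step 5
Reactants: 6 (2S,3R)-epoxy ketone
Product: 8 (2S,3S)-7,8-bis(benzyloxy)-2-[4-(benzyloxy)phenyl]-3-hydroxy-2,3-dihydro-4H-chromen-4-one, via free-phenol epoxy ketone 7 (not isolated)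
Conditions: conc. HCl, MeOH/THF, 55 °C
Reagents that add atoms: none
Why: Acid removes the methoxymethyl acetal and the freed phenol opens the epoxide at the benzylic carbon in a 6-endo-tet closure with inversion (the cyclisation of the classical chalcone-epoxide route to dihydroflavonols), so C2 becomes S, C3 keeps its configuration and ring C is 2,3-trans.

Step 6
Reactants: 8 (2S,3S)-dihydroflavonol
Product: 9 (2S,3R,4S)-7,8-bis(benzyloxy)-2-[4-(benzyloxy)phenyl]-3,4-dihydro-2H-chromene-3,4-diol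
Conditions: NaBH4, MeOH/THF, 0 °C
Reagents that add atoms: none
Why: Hydride reduction of trans-dihydroflavonols by NaBH4 should give mainly the 2,3-trans-3,4-trans diol by axial hydride delivery (the C3 descriptor changes from S to R only through CIP priorities), and the C4 configuration is erased in step 8 in any case.

Step 7
Reactants: 10 pyrogallol (benzene-1,2,3-triol)
Product: 11 2,2-diphenyl-1,3-benzodioxol-4-ol
Conditions: Ph2CCl2, Ph2O, 170 °C
Reagents that add atoms: dichlorodiphenylmethane ClC(Cl)(c1ccccc1)c1ccccc1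
Why: Double substitution of the gem-dichloride by two adjacent hydroxyls (catechol ketalisation) ties two oxygens into a diphenylmethylene ketal and leaves one phenol free, and the symmetry of pyrogallol makes the two possible ketals identical.

Step 8
Reactants: 9 (2S,3R,4S)-flavan-3,4-diol; 11 2,2-diphenyl-1,3-benzodioxol-4-ol
Product: 12 (2S,3R,4R)-7,8-bis(benzyloxy)-2-[4-(benzyloxy)phenyl]-4-(7-hydroxy-2,2-diphenyl-1,3-benzodioxol-4-yl)-3,4-dihydro-2H-chromen-3-ol
Conditions: 11 in excess (3 equiv), BF3·OEt2 (0.3 equiv), CH2Cl2/1,4-dioxane, 0 °C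
Reagents that add atoms: none
Why: In this Friedel–Crafts alkylation the Lewis acid ionises the 4-OH of 9 (lost as water) to a benzylic cation stabilised by O1 and the 7-benzyloxy group, which phenol 11 should capture at the carbon para to its free hydroxyl and from the face anti to the 3-OH (the usual 3,4-trans outcome for 2,3-trans flavan-4-yl cations), setting C4 of ring C from either C4 epimer of 9.

Step 9
Reactants: 4 4-(benzyloxy)benzaldehyde
Product: 13 ethyl (E)-3-[4-(benzyloxy)phenyl]prop-2-enoate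
Conditions: (EtO)2P(O)CH2CO2Et, NaH, THF, 0 °C → rt
Reagents that add atoms: triethyl phosphonoacetate CCOC(=O)CP(=O)(OCC)OCC
Why: Horner–Wadsworth–Emmons olefination with a stabilised phosphonate anion should give the (E)-cinnamate selectively.

Step 10
Reactants: 13 ethyl (E)-3-[4-(benzyloxy)phenyl]prop-2-enoate
Product: 14 (E)-3-[4-(benzyloxy)phenyl]prop-2-en-1-ol
Conditions: i-Bu2AlH, CH2Cl2, −78 °C
Reagents that add atoms: none
Why: 1,2-Reduction of the conjugated ester by the aluminium hydride should give the allylic alcohol without touching the alkene geometry.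

Step 11
Reactants: 14 (E)-3-[4-(benzyloxy)phenyl]prop-2-en-1-ol
Product: 15 [(2S,3S)-3-[4-(benzyloxy)phenyl]oxiran-2-yl]methanol
Conditions: Ti(Oi-Pr)4 (10 mol%), L-(+)-diethyl tartrate (12 mol%), t-BuOOH, 4 Å molecular sieves, CH2Cl2, −25 °C; non-acidic work-up
Reagents that add atoms: tert-butyl hydroperoxide CC(C)(C)OO
Why: In the Sharpless asymmetric epoxidation the L-(+)-tartrate titanium complex delivers oxygen to the face of the (E)-allylic alcohol that gives the (2S,3S)-epoxy alcohol, and the catalytic low-temperature protocol limits opening of the electron-rich aryl epoxide.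

Step 12
Reactants: 15 (2S,3S)-epoxy alcohol
Product: 16 (2R,3S)-3-[4-(benzyloxy)phenyl]oxirane-2-carbaldehyde
Conditions: Dess–Martin periodinane, pyridine, CH2Cl2, 0 °C; used at once
Reagents that add atoms: none
Why: Buffered Dess–Martin oxidation should give the aldehyde without opening the epoxide or epimerising the α-carbon (the change from 2S to 2R is a change of CIP priorities only).

Step 13
Reactants: 12 ring-D phenol (4-arylflavan-3-ol); 16 (2R,3S)-3-[4-(benzyloxy)phenyl]oxirane-2-carbaldehyde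
Product: 18 protected dimer [upper unit 2S,3R,4R; lower unit 2R,3S,4R], via ortho-hydroxyalkylated epoxy carbinol 17 (not isolated)
Conditions: n-Bu2Mg (0.55 equiv), toluene, rt; then 16 (1.3 equiv), CH2Cl2, −20 °C → rt; aq NH4Cl
Reagents that add atoms: none
Why: Proposed new method: the halide-free magnesium bis(phenoxide) of 12 should bind the aldehyde oxygen and the epoxide oxygen of 16 in a Cram chelate and deliver the only free ortho carbon of ring D to the carbonyl carbon (C4a–C4, magnesium alkoxide of 17), after which the same magnesium centre activates the epoxide and the phenoxide oxygen opens it at the benzylic carbon (O1–C2). The closest known reaction types are the ortho-specific hydroxyalkylation of magnesium phenoxides by chiral α-alkoxy aldehydes and the Lewis-acid-promoted phenol/aryl-epoxide cyclisation used for flavan-3-ols; their merger on an epoxy aldehyde as a 1,3-bis-electrophile is the new element. Ring F closes in the 6-endo-tet mode by anti (SN2-like) attack. C3 is carried over from the Sharpless epoxide with its C–O bond untouched; C2 is set by inversion at the benzylic epoxide carbon (a trans-epoxide gives 2,3-trans, also the thermodynamic outcome should the opening gain SN1 character); C4 is set by chelation-controlled addition, whose syn (threo) relation corresponds to the 3,4-trans diol. The step needs ortho-C attack over O- or para-attack (secured by the magnesium-templated six-membered transition state and the blocked para position), 6-endo over 5-exo opening (secured by the 4-benzyloxyphenyl group, which stabilises positive charge at C2) and carbonyl addition before Lewis-acid rearrangement of the epoxide (favoured by the absence of halide and the low temperature). The secondary 3-OH of ring C is much less acidic than the phenol and should stay protonated with the substoichiometric base.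

Step 14
Reactants: 18 protected dimer
Product: 19 (2R,3S,4R)-6-[(2S,3R,4S)-3,7,8-trihydroxy-2-(4-hydroxyphenyl)-3,4-dihydro-2H-chromen-4-yl]-2-(4-hydroxyphenyl)-3,4-dihydro-2H-chromene-3,4,7,8-tetrol
Conditions: H2 (1 atm), Pd(OH)2/C, THF/MeOH, rt, no acid
Reagents that add atoms: none
Why: Neutral hydrogenolysis should cleave the four benzyl aryl ethers and the diphenylmethylene ketal while leaving the benzylic 4-OH and C2–O1 bonds intact; no stereocentre is touched (the upper C4 descriptor changes from R to S through CIP priorities only).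

**Compound list**

1 | gallacetophenone, 1-(2,3,4-trihydroxyphenyl)ethan-1-one | CC(=O)c1ccc(O)c(O)c1O | starting material
2 | 1-[3,4-bis(benzyloxy)-2-hydroxyphenyl]ethan-1-one | CC(=O)c1ccc(OCc2ccccc2)c(OCc2ccccc2)c1O | intermediate
3 | 1-[3,4-bis(benzyloxy)-2-(methoxymethoxy)phenyl]ethan-1-one | CC(=O)c1ccc(OCc2ccccc2)c(OCc2ccccc2)c1OCOC | intermediate
4 | 4-(benzyloxy)benzaldehyde | O=Cc1ccc(OCc2ccccc2)cc1 | starting material
5 | (E)-1-[3,4-bis(benzyloxy)-2-(methoxymethoxy)phenyl]-3-[4-(benzyloxy)phenyl]prop-2-en-1-one | O=C(/C=C/c1ccc(OCc2ccccc2)cc1)c1ccc(OCc2ccccc2)c(OCc2ccccc2)c1OCOC | intermediate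
6 | [3,4-bis(benzyloxy)-2-(methoxymethoxy)phenyl][(2S,3R)-3-[4-(benzyloxy)phenyl]oxiran-2-yl]methanone | O=C(c1ccc(OCc2ccccc2)c(OCc2ccccc2)c1OCOC)[C@H]1O[C@@H]1c1ccc(OCc2ccccc2)cc1 | intermediate
7 | [3,4-bis(benzyloxy)-2-hydroxyphenyl][(2S,3R)-3-[4-(benzyloxy)phenyl]oxiran-2-yl]methanone | O=C(c1ccc(OCc2ccccc2)c(OCc2ccccc2)c1O)[C@H]1O[C@@H]1c1ccc(OCc2ccccc2)cc1 | intermediate (not isolated)
8 | (2S,3S)-7,8-bis(benzyloxy)-2-[4-(benzyloxy)phenyl]-3-hydroxy-2,3-dihydro-4H-chromen-4-one | O=C1c2ccc(OCc3ccccc3)c(OCc3ccccc3)c2O[C@@H](c2ccc(OCc3ccccc3)cc2)[C@@H]1O | intermediate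
9 | (2S,3R,4S)-7,8-bis(benzyloxy)-2-[4-(benzyloxy)phenyl]-3,4-dihydro-2H-chromene-3,4-diol | O[C@H]1c2ccc(OCc3ccccc3)c(OCc3ccccc3)c2O[C@@H](c2ccc(OCc3ccccc3)cc2)[C@@H]1O | intermediate
10 | pyrogallol, benzene-1,2,3-triol | Oc1cccc(O)c1O | starting material
11 | 2,2-diphenyl-1,3-benzodioxol-4-ol | Oc1cccc2OC(c3ccccc3)(c3ccccc3)Oc12 | intermediate
12 | (2S,3R,4R)-7,8-bis(benzyloxy)-2-[4-(benzyloxy)phenyl]-4-(7-hydroxy-2,2-diphenyl-1,3-benzodioxol-4-yl)-3,4-dihydro-2H-chromen-3-ol | Oc1ccc([C@H]2c3ccc(OCc4ccccc4)c(OCc4ccccc4)c3O[C@@H](c3ccc(OCc4ccccc4)cc3)[C@@H]2O)c2OC(c3ccccc3)(c3ccccc3)Oc12 | intermediate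
13 | ethyl (E)-3-[4-(benzyloxy)phenyl]prop-2-enoate | CCOC(=O)/C=C/c1ccc(OCc2ccccc2)cc1 | intermediate
14 | (E)-3-[4-(benzyloxy)phenyl]prop-2-en-1-ol | OC/C=C/c1ccc(OCc2ccccc2)cc1 | intermediate
15 | [(2S,3S)-3-[4-(benzyloxy)phenyl]oxiran-2-yl]methanol | OC[C@@H]1O[C@H]1c1ccc(OCc2ccccc2)cc1 | intermediate
16 | (2R,3S)-3-[4-(benzyloxy)phenyl]oxirane-2-carbaldehyde | O=C[C@@H]1O[C@H]1c1ccc(OCc2ccccc2)cc1 | intermediate
17 | (2S,3R,4R)-7,8-bis(benzyloxy)-2-[4-(benzyloxy)phenyl]-4-[6-[(R)-hydroxy[(2S,3S)-3-[4-(benzyloxy)phenyl]oxiran-2-yl]methyl]-7-hydroxy-2,2-diphenyl-1,3-benzodioxol-4-yl]-3,4-dihydro-2H-chromen-3-ol | Oc1c(cc([C@H]2c3ccc(OCc4ccccc4)c(OCc4ccccc4)c3O[C@@H](c3ccc(OCc4ccccc4)cc3)[C@@H]2O)c2OC(c3ccccc3)(c3ccccc3)Oc12)[C@@H](O)[C@@H]1O[C@H]1c1ccc(OCc2ccccc2)cc1 | intermediate (not isolated)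
18 | protected dimer [upper unit 2S,3R,4R; lower unit 2R,3S,4R] | C(c1ccccc1)Oc1ccc([C@H]2Oc3c(cc([C@H]4c5ccc(OCc6ccccc6)c(OCc6ccccc6)c5O[C@@H](c5ccc(OCc6ccccc6)cc5)[C@@H]4O)c4OC(c5ccccc5)(c5ccccc5)Oc34)[C@@H](O)[C@@H]2O)cc1 | intermediate
19 | (2R,3S,4R)-6-[(2S,3R,4S)-3,7,8-trihydroxy-2-(4-hydroxyphenyl)-3,4-dihydro-2H-chromen-4-yl]-2-(4-hydroxyphenyl)-3,4-dihydro-2H-chromene-3,4,7,8-tetrol [upper unit 2S,3R,4S; lower unit 2R,3S,4R] | Oc1ccc([C@H]2Oc3c(cc([C@H]4c5ccc(O)c(O)c5O[C@@H](c5ccc(O)cc5)[C@@H]4O)c(O)c3O)[C@@H](O)[C@@H]2O)cc1 | target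

**Step count and risks**

Total step count: 14. Longest linear sequence: 9 steps (steps 1–6, 8, 13 and 14, from gallacetophenone 1).

Step 13 (bears the label "Proposed new method:"). What may go wrong: rearrangement or oligomerisation of the electron-rich epoxy aldehyde at the Lewis-acidic magnesium centre before the C–C bond forms, poor facial selectivity in the carbonyl addition, 5-exo instead of 6-endo epoxide opening, or loss of the newly formed benzylic 4-hydroxyl through an ortho-quinone methide. The fallback uses the known chalcone-epoxide construction already applied to ring C, sets out from diol 9 and acetophenone 2, and comes back to the route at 19. Acid-catalysed Friedel–Crafts alkylation (TsOH cat., CH2Cl2) of 2, at the carbon para to its chelated hydroxyl, by the cation from 9 would give the 5-(flavan-4-yl)-2-hydroxyacetophenone F1. NaH/MOMCl would give its bis(methoxymethyl) ether F2. Claisen–Schmidt condensation with 4 would give the chalcone F3. Juliá–Colonna epoxidation with poly-L-leucine would give the (2R,3S)-epoxy ketone F4. HCl/MeOH would remove both acetals and close ring F to the (2R,3R)-dihydroflavonol F5. NaBH4 would give the 3,4-trans hexa-O-benzyl diol F6, and hydrogenolysis as in step 14 would give 19.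

Step 8. What may go wrong: attack of the cation ortho instead of para to the free phenol of 11 (wrong regiochemistry), or incomplete anti selectivity at C4. The fallback enforces the regiochemistry by steric blocking, sets out from 11 (with 9), and comes back at 12. TIPSCl/imidazole in DMF would give the triisopropylsilyl ether F7, whose only unhindered activated carbon is para to the silyloxy group. Coupling with 9 under the conditions of step 8 would give the silyl ether of the 4-arylflavan-3-ol F8, and Bu4NF in THF would release 12.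

Step 14. What may go wrong: hydrogenolytic loss of the benzylic 4-hydroxyl of ring F, or its ionisation on the catalyst. The fallback is an oxidation-level detour ending with a reduction known for free phenolic dihydroflavonols; it sets out from 18 and comes back at 19. MnO2 in CH2Cl2 would oxidise only the benzylic 4-OH to the protected dihydroflavonol F9. Hydrogenolysis over Pd(OH)2/C would give the free phenolic dihydroflavonol F10, and NaBH4 in EtOH would then give the 3,4-trans diol 19.

Further compounds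
F1 | step 13 | 1-[5-[(2S,3R,4R)-7,8-bis(benzyloxy)-2-[4-(benzyloxy)phenyl]-3-hydroxy-3,4-dihydro-2H-chromen-4-yl]-3,4-bis(benzyloxy)-2-hydroxyphenyl]ethan-1-one | CC(=O)c1cc([C@H]2c3ccc(OCc4ccccc4)c(OCc4ccccc4)c3O[C@@H](c3ccc(OCc4ccccc4)cc3)[C@@H]2O)c(OCc2ccccc2)c(OCc2ccccc2)c1O
F2 | step 13 | 1-[5-[(2S,3R,4R)-7,8-bis(benzyloxy)-2-[4-(benzyloxy)phenyl]-3-(methoxymethoxy)-3,4-dihydro-2H-chromen-4-yl]-3,4-bis(benzyloxy)-2-(methoxymethoxy)phenyl]ethan-1-one | CC(=O)c1cc([C@H]2c3ccc(OCc4ccccc4)c(OCc4ccccc4)c3O[C@@H](c3ccc(OCc4ccccc4)cc3)[C@@H]2OCOC)c(OCc2ccccc2)c(OCc2ccccc2)c1OCOC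
F3 | step 13 | (E)-1-[5-[(2S,3R,4R)-7,8-bis(benzyloxy)-2-[4-(benzyloxy)phenyl]-3-(methoxymethoxy)-3,4-dihydro-2H-chromen-4-yl]-3,4-bis(benzyloxy)-2-(methoxymethoxy)phenyl]-3-[4-(benzyloxy)phenyl]prop-2-en-1-one | O=C(/C=C/c1ccc(OCc2ccccc2)cc1)c1cc([C@H]2c3ccc(OCc4ccccc4)c(OCc4ccccc4)c3O[C@@H](c3ccc(OCc4ccccc4)cc3)[C@@H]2OCOC)c(OCc2ccccc2)c(OCc2ccccc2)c1OCOC
F4 | step 13 | [5-[(2S,3R,4R)-7,8-bis(benzyloxy)-2-[4-(benzyloxy)phenyl]-3-(methoxymethoxy)-3,4-dihydro-2H-chromen-4-yl]-3,4-bis(benzyloxy)-2-(methoxymethoxy)phenyl][(2R,3S)-3-[4-(benzyloxy)phenyl]oxiran-2-yl]methanone | O=C(c1cc([C@H]2c3ccc(OCc4ccccc4)c(OCc4ccccc4)c3O[C@@H](c3ccc(OCc4ccccc4)cc3)[C@@H]2OCOC)c(OCc2ccccc2)c(OCc2ccccc2)c1OCOC)[C@@H]1O[C@H]1c1ccc(OCc2ccccc2)cc1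
F5 | step 13 | (2R,3R)-7,8-bis(benzyloxy)-6-[(2S,3R,4R)-7,8-bis(benzyloxy)-2-[4-(benzyloxy)phenyl]-3-hydroxy-3,4-dihydro-2H-chromen-4-yl]-2-[4-(benzyloxy)phenyl]-3-hydroxy-2,3-dihydro-4H-chromen-4-one | O=C1c2cc([C@H]3c4ccc(OCc5ccccc5)c(OCc5ccccc5)c4O[C@@H](c4ccc(OCc5ccccc5)cc4)[C@@H]3O)c(OCc3ccccc3)c(OCc3ccccc3)c2O[C@H](c2ccc(OCc3ccccc3)cc2)[C@H]1O
F6 | step 13 | bis(4′,7,8-tri-O-benzyl) derivative of the target [upper unit 2S,3R,4R; lower unit 2R,3S,4R] | C(c1ccccc1)Oc1ccc([C@H]2Oc3c(cc([C@H]4c5ccc(OCc6ccccc6)c(OCc6ccccc6)c5O[C@@H](c5ccc(OCc6ccccc6)cc5)[C@@H]4O)c(OCc4ccccc4)c3OCc3ccccc3)[C@@H](O)[C@@H]2O)cc1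
F7 | step 8 | 2,2-diphenyl-4-[(triisopropylsilyl)oxy]-1,3-benzodioxole | CC(C)[Si](Oc1cccc2OC(c3ccccc3)(c3ccccc3)Oc12)(C(C)C)C(C)C
F8 | step 8 | (2S,3R,4R)-7,8-bis(benzyloxy)-2-[4-(benzyloxy)phenyl]-4-[2,2-diphenyl-7-[(triisopropylsilyl)oxy]-1,3-benzodioxol-4-yl]-3,4-dihydro-2H-chromen-3-ol | CC(C)[Si](Oc1ccc([C@H]2c3ccc(OCc4ccccc4)c(OCc4ccccc4)c3O[C@@H](c3ccc(OCc4ccccc4)cc3)[C@@H]2O)c2OC(c3ccccc3)(c3ccccc3)Oc12)(C(C)C)C(C)C
F9 | step 14 | 4-oxo analogue of 18 (protected dihydroflavonol; upper unit 2S,3R,4R; lower unit 2R,3R) | C(c1ccccc1)Oc1ccc([C@H]2Oc3c(cc([C@H]4c5ccc(OCc6ccccc6)c(OCc6ccccc6)c5O[C@@H](c5ccc(OCc6ccccc6)cc5)[C@@H]4O)c4OC(c5ccccc5)(c5ccccc5)Oc34)C(=O)[C@@H]2O)cc1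
F10 | step 14 | (2R,3R)-3,7,8-trihydroxy-2-(4-hydroxyphenyl)-6-[(2S,3R,4S)-3,7,8-trihydroxy-2-(4-hydroxyphenyl)-3,4-dihydro-2H-chromen-4-yl]-2,3-dihydro-4H-chromen-4-one | Oc1ccc([C@H]2Oc3c(cc([C@H]4c5ccc(O)c(O)c5O[C@@H](c5ccc(O)cc5)[C@@H]4O)c(O)c3O)C(=O)[C@@H]2O)cc1
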